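**Retrosynthetic overview**
1. Feature: in ring C (O1, C2, C3, C4, C4a, C8a) the hydroxyl-bearing C3 is bonded directly to the C4 carbonyl. The flavonol is therefore the C2-C3 dehydro form of a cyclic acyloin, and C3-C4 can be made between two former aldehyde carbons by umpolung.
2. Target <= BBr3 demethylation <= I2/DMSO dehydrogenation of the trans-dihydroflavonol <= C3-C4 by carbene-catalysed intramolecular crossed benzoin of a dialdehyde held together through O1. Ring C is the only ring formed; rings A, B and the benzyl ring are bought.
3. Dialdehyde <= oxidation of the diol <= LiAlH4 reduction of the aryloxy ester <= O1-C2 by Williamson alkylation of a 3-benzylsalicylaldehyde with an alpha-bromo arylacetate.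
4. 3-Benzylsalicylaldehyde <= ortho-formylation of the 2-benzylphenol <= aryl Grignard addition and ionic reduction on 2-hydroxy-4,6-dimethoxybenzaldehyde, whose formyl carbon becomes the C8 benzyl CH2.

Key step: step 8

Assumption: the target is achiral, so every stereocentre on the way is carried as a racemate. Where a name or SMILES shows a configuration, it depicts one enantiomer, and only the relative configuration has meaning.

Design remark: only the ring A aldehyde can act as the acyl anion donor, because an acyl anion equivalent at C3 has the O1 aryloxide as a leaving group on the neighbouring C2. For this reason the catalyst is an N-ethyl thiazolium salt, the amine is kept weak and substoichiometric, and the dialdehyde is made by an oxidation that uses no trialkylamine.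

**Step 1**
Reactants: 1 2-hydroxy-4,6-dimethoxybenzaldehyde; 2 4-methoxyphenylmagnesium bromide (commercial THF solution)
Product: 3 2-[(R)-hydroxy(4-methoxyphenyl)methyl]-3,5-dimethoxyphenol (racemate)
Conditions: 2 (2.5 equiv), THF, 0 °C to rt; aq NH4Cl; crude product taken on
Reagents that add atoms: none
Why: Grignard 1,2-addition: the first equivalent of 2 deprotonates the phenol, a second adds to the magnesium-chelated aldehyde, and the new carbinol centre, formed without control as a racemate, is removed in step 2.

**Step 2**
Reactants: 3 2-[(R)-hydroxy(4-methoxyphenyl)methyl]-3,5-dimethoxyphenol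
Product: 4 3,5-dimethoxy-2-(4-methoxybenzyl)phenol
Conditions: Et3SiH (5 equiv), CF3CO2H (5 equiv), CH2Cl2, 0 °C, slow addition of 3
Reagents that add atoms: none
Why: Ionic hydrogenation: CF3CO2H ionises the benzhydrol to a cation stabilised by both electron-rich rings, and excess Et3SiH should trap it by hydride transfer before it can alkylate another arene, slow addition of 3 keeping the cation dilute.

**Step 3**
Reactants: 4 3,5-dimethoxy-2-(4-methoxybenzyl)phenol
Product: 5 2-hydroxy-4,6-dimethoxy-3-(4-methoxybenzyl)benzaldehyde
Conditions: MgCl2 (2 equiv), Et3N (4 equiv), (CH2O)n (6 equiv), MeCN, reflux; then 1 M HCl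
Reagents that add atoms: paraformaldehyde (reacts as formaldehyde), C=O
Why: Magnesium-mediated ortho-formylation (Casnati-Skattebol reaction): formaldehyde is delivered within the magnesium phenoxide complex to the only free ortho carbon and not to the carbon between the two methoxy groups, and a second formaldehyde accepts hydride to raise the new carbon to the aldehyde level.

**Step 4**
Reactants: 6 methyl 4-methoxyphenylacetate
Product: 7 methyl (2S)-2-bromo-2-(4-methoxyphenyl)acetate (racemate)
Conditions: NBS (1.05 equiv), AIBN (cat.), PhCF3, reflux; used without storage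
Reagents that add atoms: N-bromosuccinimide, O=C1CCC(=O)N1Br
Why: Wohl-Ziegler bromination: in a non-polar solvent the radical chain abstracts the hydrogen at the carbon that is both benzylic and alpha to the ester, which should outrun ionic bromination of the anisole ring, and the new centre is racemic.

**Step 5**
Reactants: 5 2-hydroxy-4,6-dimethoxy-3-(4-methoxybenzyl)benzaldehyde; 7 methyl (2S)-2-bromo-2-(4-methoxyphenyl)acetate
Product: 8 methyl (2R)-2-[2-formyl-3,5-dimethoxy-6-(4-methoxybenzyl)phenoxy]-2-(4-methoxyphenyl)acetate (racemate)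
Conditions: K2CO3 (2 equiv), DMF, rt
Reagents that add atoms: none
Why: Williamson ether synthesis: the phenoxide of 5 displaces the bromide, activated by both the ester and the anisyl group, in an SN2 reaction that forms O1-C2 as a racemic centre, and room temperature keeps the ester enolate of 8 from adding to the flanked, electron-rich aldehyde.

**Step 6**
Reactants: 8 methyl (2R)-2-[2-formyl-3,5-dimethoxy-6-(4-methoxybenzyl)phenoxy]-2-(4-methoxyphenyl)acetate
Product: 9 (2R)-2-[2-(hydroxymethyl)-3,5-dimethoxy-6-(4-methoxybenzyl)phenoxy]-2-(4-methoxyphenyl)ethan-1-ol (racemate)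
Conditions: LiAlH4 (2 equiv), THF, 0 °C; Fieser work-up (H2O, aq NaOH, H2O)
Reagents that add atoms: none
Why: LiAlH4 reduction takes the ester and the aldehyde to primary alcohols in one operation without touching the aryl ethers or the C2 centre, and the basic work-up spares the acid-labile trialkoxybenzyl alcohol.

**Step 7**
Reactants: 9 (2R)-2-[2-(hydroxymethyl)-3,5-dimethoxy-6-(4-methoxybenzyl)phenoxy]-2-(4-methoxyphenyl)ethan-1-ol
Product: 10 (2R)-2-[2-formyl-3,5-dimethoxy-6-(4-methoxybenzyl)phenoxy]-2-(4-methoxyphenyl)acetaldehyde (racemate)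
Conditions: Dess-Martin periodinane (2.6 equiv), pyridine (6 equiv), CH2Cl2, 0 °C to rt; short filtration, used at once
Reagents that add atoms: none
Why: Dess-Martin oxidation: both primary alcohols are raised to aldehydes at or below room temperature in a pyridine-buffered medium without trialkylamine, so the easily enolised C2-H aldehyde should survive and over-oxidation to acids is not expected.

**Step 8**
Reactants: 10 (2R)-2-[2-formyl-3,5-dimethoxy-6-(4-methoxybenzyl)phenoxy]-2-(4-methoxyphenyl)acetaldehyde
Product: 12 (2R,3R)-3-hydroxy-5,7-dimethoxy-8-(4-methoxybenzyl)-2-(4-methoxyphenyl)chroman-4-one (trans; racemate), via Breslow enaminol 11 (not isolated)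
Conditions: 3-ethyl-5-(2-hydroxyethyl)-4-methylthiazolium bromide (20 mol %), Et3N (40 mol %), degassed t-BuOH/THF, 0.01 M, 40 °C, Ar
Reagents that add atoms: none
Why: Proposed new method: Et3N frees the thiazol-2-ylidene, which adds to the ring A aldehyde; proton transfer gives Breslow enaminol 11, an acyl anion equivalent at C4, whose nucleophilic carbon attacks the tethered aliphatic aldehyde carbon (C3), and collapse of the adduct returns the carbene and unveils the C4 ketone. The closest known reaction types are the carbene-catalysed intramolecular crossed benzoin of 2-(2-oxoalkoxy)benzaldehydes, an aldehyde-ketone pairing that gives 3-alkyl-3-hydroxychroman-4-ones, and the thiazolium-catalysed acyloin cyclisation of simple aliphatic dialdehydes, whereas an aryl aldehyde paired with an alpha-aryloxy aldehyde has not been shown. Ring C closes in the 6-exo-trig mode, the attacked C3=O bond lying outside the new six-membered ring. The new C3 centre is set relative to C2 by a chair-like transition state that keeps the C2 aryl group equatorial, and the amine corrects any cis material through the C3-C4 enediol to the diequatorial trans isomer. The step needs donor selectivity, because an enaminol formed at C3 would expel the O1 aryloxide from C2 (internal redox with acyl transfer) instead of closing the ring; the ring A aldehyde is favoured as donor by the much more acidic benzylic C-H of its carbene adduct and by an N-ethyl thiazolium salt, the type customarily chosen for aromatic donors, while the unconjugated C3 aldehyde is by far the better acceptor. High dilution, a weak amine in substoichiometric amount and exclusion of air hold back dimerisation, the 5-exo aldol attack of C2 on the ring A aldehyde and oxidation of 11.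

**Step 9**
Reactants: 12 (2R,3R)-3-hydroxy-5,7-dimethoxy-8-(4-methoxybenzyl)-2-(4-methoxyphenyl)chroman-4-one
Product: 14 3-hydroxy-5,7-dimethoxy-8-(4-methoxybenzyl)-2-(4-methoxyphenyl)-4H-chromen-4-one, via chromane-3,4-dione 13 (not isolated)
Conditions: I2 (20 mol %), DMSO, 100 °C
Reagents that add atoms: none
Why: Iodine-catalysed DMSO oxidation of an acyloin to a 1,2-dione: the C3-C4 enediol of 12 is oxidised to dione 13, whose C2-H enolises at once to the aromatic 3-hydroxychromone, DMSO returns HI to I2, and both stereocentres disappear so that cis and trans material converge.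

**Step 10**
Reactants: 14 3-hydroxy-5,7-dimethoxy-8-(4-methoxybenzyl)-2-(4-methoxyphenyl)-4H-chromen-4-one
Product: 15 8-C-p-hydroxybenzylkaempferol
Conditions: BBr3 (10 equiv), CH2Cl2, -78 °C to rt; then ice-water
Reagents that add atoms: none
Why: Lewis acid ether cleavage: BBr3 binds each methoxy oxygen and bromide attacks the methyl carbon, which should free all four phenols at or below room temperature, mild enough to avoid acid-induced ring C opening and reclosure (Wessely-Moser rearrangement) or migration of the C8 benzyl group.

**Compound list**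
1 | 2-hydroxy-4,6-dimethoxybenzaldehyde | COc1cc(O)c(C=O)c(OC)c1 | starting material
2 | 4-methoxyphenylmagnesium bromide | COc1ccc([Mg]Br)cc1 | starting material
3 | 2-[(R)-hydroxy(4-methoxyphenyl)methyl]-3,5-dimethoxyphenol (racemate) | COc1ccc(cc1)[C@@H](O)c1c(O)cc(OC)cc1OC | intermediate
4 | 3,5-dimethoxy-2-(4-methoxybenzyl)phenol | COc1ccc(Cc2c(O)cc(OC)cc2OC)cc1 | intermediate
5 | 2-hydroxy-4,6-dimethoxy-3-(4-methoxybenzyl)benzaldehyde | COc1ccc(Cc2c(O)c(C=O)c(OC)cc2OC)cc1 | intermediate
6 | methyl 4-methoxyphenylacetate | COC(=O)Cc1ccc(OC)cc1 | starting material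
7 | methyl (2S)-2-bromo-2-(4-methoxyphenyl)acetate (racemate) | COc1ccc(cc1)[C@H](Br)C(=O)OC | intermediate
8 | methyl (2R)-2-[2-formyl-3,5-dimethoxy-6-(4-methoxybenzyl)phenoxy]-2-(4-methoxyphenyl)acetate (racemate) | COc1ccc(cc1)[C@@H](Oc1c(Cc2ccc(OC)cc2)c(OC)cc(OC)c1C=O)C(=O)OC | intermediate
9 | (2R)-2-[2-(hydroxymethyl)-3,5-dimethoxy-6-(4-methoxybenzyl)phenoxy]-2-(4-methoxyphenyl)ethan-1-ol (racemate) | COc1ccc(cc1)[C@@H](Oc1c(Cc2ccc(OC)cc2)c(OC)cc(OC)c1CO)CO | intermediate
10 | (2R)-2-[2-formyl-3,5-dimethoxy-6-(4-methoxybenzyl)phenoxy]-2-(4-methoxyphenyl)acetaldehyde (racemate) | COc1ccc(cc1)[C@@H](Oc1c(Cc2ccc(OC)cc2)c(OC)cc(OC)c1C=O)C=O | intermediate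
11 | Breslow enaminol: (2R)-2-{2-[[3-ethyl-5-(2-hydroxyethyl)-4-methylthiazol-2(3H)-ylidene](hydroxy)methyl]-3,5-dimethoxy-6-(4-methoxybenzyl)phenoxy}-2-(4-methoxyphenyl)acetaldehyde (racemate) | COc1ccc(cc1)[C@@H](Oc1c(Cc2ccc(OC)cc2)c(OC)cc(OC)c1C(O)=C1SC(CCO)=C(C)N1CC)C=O | intermediate (not isolated)
12 | (2R,3R)-3-hydroxy-5,7-dimethoxy-8-(4-methoxybenzyl)-2-(4-methoxyphenyl)chroman-4-one (trans; racemate) | COc1ccc(cc1)[C@@H]1[C@H](C(=O)c2c(OC)cc(OC)c(Cc3ccc(OC)cc3)c2O1)O | intermediate
13 | (2R)-5,7-dimethoxy-8-(4-methoxybenzyl)-2-(4-methoxyphenyl)chromane-3,4-dione (racemate) | COc1ccc(cc1)[C@@H]1C(=O)C(=O)c2c(OC)cc(OC)c(Cc3ccc(OC)cc3)c2O1 | intermediate (not isolated)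
14 | 3-hydroxy-5,7-dimethoxy-8-(4-methoxybenzyl)-2-(4-methoxyphenyl)-4H-chromen-4-one | COc1ccc(cc1)-c1oc2c(Cc3ccc(OC)cc3)c(OC)cc(OC)c2c(=O)c1O | intermediate
15 | 8-C-p-hydroxybenzylkaempferol: 3,5,7-trihydroxy-8-(4-hydroxybenzyl)-2-(4-hydroxyphenyl)-4H-chromen-4-one | O=c1c(O)c(-c2ccc(O)cc2)oc2c(Cc3ccc(O)cc3)c(O)cc(O)c12 | target

**Step count**
Total step count: 10. Longest linear sequence: 9 (steps 1-3 and 5-10; step 4 is the side branch).

**Steps most likely to fail**

**Step 8.**
- Risk: the carbene may engage the aliphatic aldehyde first. Loss of the O1 aryloxide from C2 and acyl transfer would then consume the substrate irreversibly.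
- Risk: enaminol formation at the di-ortho-substituted, electron-rich ring A aldehyde may be too slow.
- Risk: amine-induced enolisation at C2 may divert material into a five-membered aldol closure.
- Fallback: known chemistry that builds ring C by the chalcone route instead of by umpolung. It sets out from 4 and comes back at 14. Friedel-Crafts/Fries acetylation of 4 at the free ortho carbon (Ac2O, BF3·OEt2, heat) should give 1-[2-hydroxy-4,6-dimethoxy-3-(4-methoxybenzyl)phenyl]ethan-1-one F1. Claisen-Schmidt condensation with 4-methoxybenzaldehyde (KOH, EtOH, rt) should give the chalcone (E)-1-[2-hydroxy-4,6-dimethoxy-3-(4-methoxybenzyl)phenyl]-3-(4-methoxyphenyl)prop-2-en-1-one F2. Oxidative cyclisation (cat. I2, DMSO, 130 °C) should give the flavone 5,7-dimethoxy-8-(4-methoxybenzyl)-2-(4-methoxyphenyl)-4H-chromen-4-one F3. Oxidation of its C2-C3 double bond with dimethyldioxirane (acetone/CH2Cl2, 0 °C), followed by a trace of p-TsOH in the same flask, installs the C3 hydroxyl and delivers 14.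

**Step 7.**
- Risk: acetic acid released by the periodinane may ionise the trialkoxybenzyl alcohol.
- Risk: the first-formed aldehyde may close to a lactol with the remaining alcohol and be over-oxidised.
- Risk: the alpha-aryloxy arylacetaldehyde may enolise, undergo aldol closure or degrade during work-up.
- Fallback: no diol and no oxidation; the ester is partly reduced while the ring A aldehyde is masked. It sets out from 8 and comes back at 10. Acetalisation (HC(OMe)3, cat. PPTS, MeOH) should give methyl (2R)-2-[2-(dimethoxymethyl)-3,5-dimethoxy-6-(4-methoxybenzyl)phenoxy]-2-(4-methoxyphenyl)acetate F4. Reduction with i-Bu2AlH (1.1 equiv, toluene, -78 °C) should stop at the chelated tetrahedral aluminate of the alpha-aryloxy ester. On quench this gives (2R)-2-[2-(dimethoxymethyl)-3,5-dimethoxy-6-(4-methoxybenzyl)phenoxy]-2-(4-methoxyphenyl)acetaldehyde F5. Brief treatment with PPTS in aqueous acetone hydrolyses the very labile electron-rich aryl acetal and returns 10.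

**Step 5.**
- Risk: O-alkylation of a hydrogen-bonded phenoxide flanked on both sides may be slow. It would then compete with solvolysis of the ionisable bromide, C-alkylation of ring A and carbonate-induced aldol closure of the product.
- Fallback: a redox condensation under neutral conditions instead of halide displacement. It sets out from 6 and 5 and comes back at 8. Enolate hydroxylation of 6 (NaN(SiMe3)2, then 2-(phenylsulfonyl)-3-phenyloxaziridine, THF, -78 °C; Davis oxidation) should give methyl (2S)-2-hydroxy-2-(4-methoxyphenyl)acetate F6, as the racemate. A Mitsunobu reaction of F6 with phenol 5 (PPh3, DIAD, toluene, 0 °C to rt) should form O1-C2 with inversion and give 8.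

**Further compounds**
F1 | step 8 | 1-[2-hydroxy-4,6-dimethoxy-3-(4-methoxybenzyl)phenyl]ethan-1-one | CC(=O)c1c(O)c(Cc2ccc(OC)cc2)c(OC)cc1OC
F2 | step 8 | (E)-1-[2-hydroxy-4,6-dimethoxy-3-(4-methoxybenzyl)phenyl]-3-(4-methoxyphenyl)prop-2-en-1-one | COc1ccc(/C=C/C(=O)c2c(O)c(Cc3ccc(OC)cc3)c(OC)cc2OC)cc1
F3 | step 8 | 5,7-dimethoxy-8-(4-methoxybenzyl)-2-(4-methoxyphenyl)-4H-chromen-4-one | COc1ccc(cc1)-c1cc(=O)c2c(OC)cc(OC)c(Cc3ccc(OC)cc3)c2o1
F4 | step 7 | methyl (2R)-2-[2-(dimethoxymethyl)-3,5-dimethoxy-6-(4-methoxybenzyl)phenoxy]-2-(4-methoxyphenyl)acetate (racemate) | COc1ccc(cc1)[C@@H](Oc1c(Cc2ccc(OC)cc2)c(OC)cc(OC)c1C(OC)OC)C(=O)OC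
F5 | step 7 | (2R)-2-[2-(dimethoxymethyl)-3,5-dimethoxy-6-(4-methoxybenzyl)phenoxy]-2-(4-methoxyphenyl)acetaldehyde (racemate) | COc1ccc(cc1)[C@@H](Oc1c(Cc2ccc(OC)cc2)c(OC)cc(OC)c1C(OC)OC)C=O
F6 | step 5 | methyl (2S)-2-hydroxy-2-(4-methoxyphenyl)acetate (racemate) | COc1ccc(cc1)[C@H](O)C(=O)OC
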